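**Plan**

Ring A is the methyl benzoate ring (C1 CO2Me, C2 O-aryl, C4 OH, C6 pentyl). Ring B is the salicylic acid ring, numbered C1' (CO2H), C2' (OH), C3' (H), C4' (OMe), C5' (O-ring A), C6' (pentyl).
Enabling feature: C2'-C3'-C4'-C5' of ring B carry O, H, O, O as a 4-aryloxy-1,3-dimethoxy-1-silyloxybuta-1,3-diene does, and C1' and C6' carry carboxyl and pentyl as the two alkyne carbons of an oct-2-ynoate do. Ring B is thus a 4-methoxysalicylate suited to a Diels-Alder reaction followed by aromatization.
Retrosynthesis: the two benzyl groups are cut first, then the ring B bonds C5'-C6' and C1'-C2' (cycloaddition), then the O-CH2 bond between the ring A oxygen and the future C5' (Williamson), and last the benzyl ether, methyl ester and carboxyl carbon of ring A, back to olivetol.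
Forward: ring A is completed from olivetol (carboxylation, methyl ester, 4-O-benzyl ether) and its C2 phenol is alkylated with methyl (E)-4-chloro-3-methoxybut-2-enoate. The enoate is converted into the silyl ketene acetal diene, ring B is built onto the ether oxygen by cycloaddition with benzyl oct-2-ynoate, and hydrogenolysis ends the route.
Stereochemistry: the target has no stereocentre. The selectivity questions are the regiochemistry of the cycloaddition (polarity matching) and the differentiation of the two ring A phenols (hydrogen bonding to the ester).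

Key step: step 7

Assumption: diene 7 is written as the 1Z,3E isomer (aryloxy group on the outside of the s-cis diene); the geometry at the acetal carbon does not affect the product, because that carbon becomes the sp2 carbon C2' of ring B.

**Route**

Step 1
Reactants: 1 olivetol (5-pentylbenzene-1,3-diol)
Product: 2 olivetolic acid (2,4-dihydroxy-6-pentylbenzoic acid)
Conditions: MeOMgOCO2Me (2 M in DMF, 8 equiv), 120 °C, N2; then ice-cold 2 M HCl
Reagents that add atoms: methoxymagnesium methyl carbonate (MeOMgOCO2Me), COC(=O)O[Mg]OC
Why: This is a Kolbe-Schmitt-type ortho-carboxylation of the magnesium resorcinolate, which should occur ortho to one hydroxyl and para to the other, the magnesium chelate of the β-resorcylate holding the product against decarboxylation until the cold acidic work-up.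

Step 2
Reactants: 2 olivetolic acid
Product: 3 methyl 2,4-dihydroxy-6-pentylbenzoate (methyl olivetolate)
Conditions: MeI (1.2 equiv), KHCO3 (1.5 equiv), DMF, rt
Reagents that add atoms: iodomethane (MeI), CI
Why: KHCO3 ionises only the carboxylic acid, so SN2 O-alkylation of the carboxylate by MeI should give the methyl ester and leave both phenols free.

Step 3
Reactants: 3 methyl 2,4-dihydroxy-6-pentylbenzoate
Product: 4 methyl 4-benzyloxy-2-hydroxy-6-pentylbenzoate
Conditions: BnBr (1.05 equiv), K2CO3 (1.1 equiv), acetone, reflux
Reagents that add atoms: benzyl bromide, BrCc1ccccc1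
Why: The C4 hydroxyl is the more acidic and unhindered phenol while the C2 hydroxyl is held in a hydrogen bond to the ester carbonyl, so Williamson etherification with one equivalent of BnBr should be selective for O4.

Step 4
Reactants: 4 methyl 4-benzyloxy-2-hydroxy-6-pentylbenzoate; 5 methyl (E)-4-chloro-3-methoxybut-2-enoate
Product: 6 methyl (E)-4-[5-benzyloxy-2-(methoxycarbonyl)-3-pentylphenoxy]-3-methoxybut-2-enoate
Conditions: 5 (1.3 equiv), K2CO3 (2 equiv), KI (0.1 equiv), DMF, 60 °C
Reagents that add atoms: none
Why: Under more forcing Williamson conditions (DMF, iodide catalysis) the chelated C2 phenoxide should displace the activated primary chloride of 5 by SN2, which joins the ring A oxygen to the future C5' without a crowded aryl C-O coupling and keeps the E enol ether.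

Step 5
Reactants: 6 methyl (E)-4-[5-benzyloxy-2-(methoxycarbonyl)-3-pentylphenoxy]-3-methoxybut-2-enoate
Product: 7 methyl 4-benzyloxy-2-{[(1Z,3E)-2,4-dimethoxy-4-(trimethylsilyloxy)buta-1,3-dien-1-yl]oxy}-6-pentylbenzoate
Conditions: LiN(i-Pr)2 (1.1 equiv, commercial solution), Me3SiCl (1.5 equiv, present from the start), THF, −78 °C to 0 °C; pentane, filtration under Ar, no aqueous work-up; used crude
Reagents that add atoms: chlorotrimethylsilane (Me3SiCl), C[Si](C)(C)Cl
Why: γ-Deprotonation of the β-methoxy enoate (vinylogous ester enolisation, the OCH2 group being cis to the ester in the E isomer) followed by O-silylation is the standard entry to 1,3-dialkoxy-1-silyloxybuta-1,3-dienes, and in situ trapping at −78 °C should outrun attack of the dienolate on the hindered ring A ester.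

Step 6
Reactants: 8 oct-2-ynoic acid
Product: 9 benzyl oct-2-ynoate
Conditions: BnBr (1.1 equiv), K2CO3 (1.2 equiv), DMF, rt
Reagents that add atoms: benzyl bromide, BrCc1ccccc1
Why: SN2 alkylation of the carboxylate gives the benzyl ester without the nucleophilic acylation catalysts that can add to the conjugated triple bond.

Step 7
Reactants: 7 methyl 4-benzyloxy-2-{[(1Z,3E)-2,4-dimethoxy-4-(trimethylsilyloxy)buta-1,3-dien-1-yl]oxy}-6-pentylbenzoate; 9 benzyl oct-2-ynoate
Product: 12 benzyl 5-[5-benzyloxy-2-(methoxycarbonyl)-3-pentylphenoxy]-2-hydroxy-4-methoxy-6-pentylbenzoate, via cyclohexa-1,4-diene cycloadduct 10 (not isolated), via ring B trimethylsilyl ether 11 (not isolated)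
Conditions: 9 (3 equiv), toluene (concentrated), sealed tube, 110 °C, Ar; then 1 M HCl, THF, rt
Reagents that add atoms: none
Why: The electron-rich silyl ketene acetal diene 7 and the electron-poor alkynoate 9 should undergo a concerted but strongly asynchronous normal-demand Diels-Alder reaction, the aryloxy-bearing terminus bonding in advance to the β-carbon of the ynoate (C5'-C6') while the acetal carbon closes onto the α-carbon (C1'-C2'). The closest known reaction type is the cycloaddition of 1,3-dialkoxy-1-silyloxybuta-1,3-dienes with acetylenic esters, which gives 4-alkoxysalicylates after loss of alcohol; here the diene carries an additional 4-aryloxy group and the alkyne a β-alkyl group, hence the heating and the excess of 9. Ring B closes by intermolecular [4+2] cycloaddition (four diene carbons plus the two alkyne carbons) to cyclohexa-1,4-diene 10, which aromatizes by 1,4-elimination of methanol (the C2' methoxy group leaves through an oxygen-stabilised cation and the C5' hydrogen is lost) to silyl ether 11, and dilute acid then frees the C2' phenol, hydrogen-bonded to the benzyl ester. The two stereocentres of 10 (C2' and C5', cis-related through suprafacial addition to the 1Z,3E diene) are transient and are erased on aromatization, so no stereocontrol is needed. The selectivity required is regiochemical, C5' to the pentyl-bearing alkyne carbon, and it is secured by matched polarisation: the three oxygen donors at the acetal carbon and at C4' place the largest HOMO coefficient of 7 on the aryloxy-bearing terminus, outweighing the opposing effect of the single aryloxy donor, and the largest LUMO coefficient of 9 lies on its β-carbon. Expulsion of the ring A phenoxide instead of methanol cannot give an arene because C2' carries no hydrogen, and the methyl ester and benzyl ether of ring A are inert at this temperature.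

Step 8
Reactants: 12 benzyl 5-[5-benzyloxy-2-(methoxycarbonyl)-3-pentylphenoxy]-2-hydroxy-4-methoxy-6-pentylbenzoate
Product: 13 epiphorellic acid 1 (2-hydroxy-5-[5-hydroxy-2-(methoxycarbonyl)-3-pentylphenoxy]-4-methoxy-6-pentylbenzoic acid)
Conditions: H2 (1 atm), 10% Pd/C, EtOAc, rt
Reagents that add atoms: none
Why: Hydrogenolysis of the benzyl ester and the benzyl aryl ether over palladium on carbon is neutral and runs at room temperature, so the decarboxylation-prone ring B salicylic acid, the ring A methyl ester, the diaryl ether and the aryl methyl ether should all survive.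

**Compound list**

1 | olivetol (5-pentylbenzene-1,3-diol) | CCCCCc1cc(O)cc(O)c1 | starting material
2 | olivetolic acid (2,4-dihydroxy-6-pentylbenzoic acid) | CCCCCc1cc(O)cc(O)c1C(=O)O | intermediate
3 | methyl 2,4-dihydroxy-6-pentylbenzoate | CCCCCc1cc(O)cc(O)c1C(=O)OC | intermediate
4 | methyl 4-benzyloxy-2-hydroxy-6-pentylbenzoate | CCCCCc1cc(OCc2ccccc2)cc(O)c1C(=O)OC | intermediate
5 | methyl (E)-4-chloro-3-methoxybut-2-enoate | CO/C(CCl)=C/C(=O)OC | starting material
6 | methyl (E)-4-[5-benzyloxy-2-(methoxycarbonyl)-3-pentylphenoxy]-3-methoxybut-2-enoate | CCCCCc1cc(OCc2ccccc2)cc(OC/C(OC)=C\C(=O)OC)c1C(=O)OC | intermediate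
7 | methyl 4-benzyloxy-2-{[(1Z,3E)-2,4-dimethoxy-4-(trimethylsilyloxy)buta-1,3-dien-1-yl]oxy}-6-pentylbenzoate | CCCCCc1cc(OCc2ccccc2)cc(O/C=C(\OC)/C=C(OC)/O[Si](C)(C)C)c1C(=O)OC | intermediate
8 | oct-2-ynoic acid | CCCCCC#CC(=O)O | starting material
9 | benzyl oct-2-ynoate | CCCCCC#CC(=O)OCc1ccccc1 | intermediate
10 | benzyl 3-[5-benzyloxy-2-(methoxycarbonyl)-3-pentylphenoxy]-4,6-dimethoxy-2-pentyl-6-(trimethylsilyloxy)cyclohexa-1,4-diene-1-carboxylate (racemic; aryloxy and silyloxy groups cis; one enantiomer drawn) | CCCCCc1cc(OCc2ccccc2)cc(O[C@H]2C(OC)=C[C@@](OC)(O[Si](C)(C)C)C(C(=O)OCc3ccccc3)=C2CCCCC)c1C(=O)OC | intermediate (not isolated)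
11 | benzyl 5-[5-benzyloxy-2-(methoxycarbonyl)-3-pentylphenoxy]-4-methoxy-6-pentyl-2-(trimethylsilyloxy)benzoate | CCCCCc1cc(OCc2ccccc2)cc(Oc2c(OC)cc(O[Si](C)(C)C)c(C(=O)OCc3ccccc3)c2CCCCC)c1C(=O)OC | intermediate (not isolated)
12 | benzyl 5-[5-benzyloxy-2-(methoxycarbonyl)-3-pentylphenoxy]-2-hydroxy-4-methoxy-6-pentylbenzoate | CCCCCc1cc(OCc2ccccc2)cc(Oc2c(OC)cc(O)c(C(=O)OCc3ccccc3)c2CCCCC)c1C(=O)OC | intermediate
13 | epiphorellic acid 1 (2-hydroxy-5-[5-hydroxy-2-(methoxycarbonyl)-3-pentylphenoxy]-4-methoxy-6-pentylbenzoic acid) | CCCCCc1cc(O)cc(Oc2c(OC)cc(O)c(C(=O)O)c2CCCCC)c1C(=O)OC | target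

**Step count**

Total steps: 8. Longest linear sequence: 7 steps (steps 1, 2, 3, 4, 5, 7, 8, from olivetol); step 6 is a one-step side branch.

**Steps most likely to fail**

Step 7 (cycloaddition and aromatization). Both bond-forming termini are substituted (aryloxy on the diene, pentyl on the alkyne), so ring formation may be slow. Thermal silyl migration or protodesilylation of the diene by the methanol set free may then outrun it, and a stepwise Michael pathway could erode the regiochemistry. The fallback raises the dienophile to the aldehyde oxidation level. It sets out from diene 7, which would be heated at 60-80 °C in toluene with commercial oct-2-ynal, a more reactive dienophile with the same polarisation. The same cycloaddition, loss of methanol and acidic desilylation would give methyl 4-benzyloxy-2-(3-formyl-4-hydroxy-6-methoxy-2-pentylphenoxy)-6-pentylbenzoate F1. Chlorite oxidation of the aldehyde (NaClO2, NaH2PO4, 2-methylbut-2-ene, t-BuOH-H2O) would give 5-[5-benzyloxy-2-(methoxycarbonyl)-3-pentylphenoxy]-2-hydroxy-4-methoxy-6-pentylbenzoic acid F2. Hydrogenolysis of its single benzyl ether (H2, Pd/C, EtOAc) comes back to the route at target 13.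

Step 5 (diene formation). The lithium dienolate may close onto the neighbouring ring A ester in a five-membered Dieckmann-type reaction. The base may instead remove a benzylic hydrogen of the pentyl chain. Silylation may give the diene isomer with the aryloxy group on the inside, which would cycloadd sluggishly. The diene may also hydrolyse on handling. The fallback avoids the strong base and uses a bis-silyl diene. It sets out from 6, whose enol ether would be hydrolysed (1 M HCl, THF, rt) to methyl 4-[5-benzyloxy-2-(methoxycarbonyl)-3-pentylphenoxy]-3-oxobutanoate F3. Soft enolisation (Me3SiOSO2CF3 2.2 equiv, Et3N, Et2O, 0 °C) would give methyl 4-benzyloxy-2-{[(1Z,3E)-4-methoxy-2,4-bis(trimethylsilyloxy)buta-1,3-dien-1-yl]oxy}-6-pentylbenzoate F4. Cycloaddition of this diene with 9 under the conditions of step 7 and acidic work-up would give benzyl 5-[5-benzyloxy-2-(methoxycarbonyl)-3-pentylphenoxy]-2,4-dihydroxy-6-pentylbenzoate F5. Its C4' hydroxyl, the only one not hydrogen-bonded to the ester, would be methylated selectively (MeI, K2CO3, acetone), which comes back to the route at 12.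

Step 1 (carboxylation). Carboxylation may also occur at C2 between the two hydroxyls, may stop short of completion, or may be reversed by decarboxylation during work-up. The fallback brings in the carboxyl carbon as a formyl group. It sets out from 1, which on Vilsmeier-Haack formylation (POCl3, DMF; then aqueous NaOAc) would give 2,4-dihydroxy-6-pentylbenzaldehyde F6. Selective benzylation of the non-chelated hydroxyl (BnBr, K2CO3, acetone) would give 4-benzyloxy-2-hydroxy-6-pentylbenzaldehyde F7. Chlorite oxidation (NaClO2, NaH2PO4, H2NSO3H, dioxane-H2O) would give 4-benzyloxy-2-hydroxy-6-pentylbenzoic acid F8. Esterification (MeI, KHCO3, DMF) comes back to the route at 4.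

**Further compounds**

F1 | step 7 | methyl 4-benzyloxy-2-(3-formyl-4-hydroxy-6-methoxy-2-pentylphenoxy)-6-pentylbenzoate | CCCCCc1cc(OCc2ccccc2)cc(Oc2c(OC)cc(O)c(C=O)c2CCCCC)c1C(=O)OC
F2 | step 7 | 5-[5-benzyloxy-2-(methoxycarbonyl)-3-pentylphenoxy]-2-hydroxy-4-methoxy-6-pentylbenzoic acid | CCCCCc1cc(OCc2ccccc2)cc(Oc2c(OC)cc(O)c(C(=O)O)c2CCCCC)c1C(=O)OC
F3 | step 5 | methyl 4-[5-benzyloxy-2-(methoxycarbonyl)-3-pentylphenoxy]-3-oxobutanoate | CCCCCc1cc(OCc2ccccc2)cc(OCC(=O)CC(=O)OC)c1C(=O)OC
F4 | step 5 | methyl 4-benzyloxy-2-{[(1Z,3E)-4-methoxy-2,4-bis(trimethylsilyloxy)buta-1,3-dien-1-yl]oxy}-6-pentylbenzoate | CCCCCc1cc(OCc2ccccc2)cc(O/C=C(\O[Si](C)(C)C)/C=C(OC)/O[Si](C)(C)C)c1C(=O)OC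
F5 | step 5 | benzyl 5-[5-benzyloxy-2-(methoxycarbonyl)-3-pentylphenoxy]-2,4-dihydroxy-6-pentylbenzoate | CCCCCc1cc(OCc2ccccc2)cc(Oc2c(O)cc(O)c(C(=O)OCc3ccccc3)c2CCCCC)c1C(=O)OC
F6 | step 1 | 2,4-dihydroxy-6-pentylbenzaldehyde | CCCCCc1cc(O)cc(O)c1C=O
F7 | step 1 | 4-benzyloxy-2-hydroxy-6-pentylbenzaldehyde | CCCCCc1cc(OCc2ccccc2)cc(O)c1C=O
F8 | step 1 | 4-benzyloxy-2-hydroxy-6-pentylbenzoic acid | CCCCCc1cc(OCc2ccccc2)cc(O)c1C(=O)O
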